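**Plan**

- Retrosynthesis: in each ring both quinone carbonyls are late oxidations. The C4 carbonyl goes back to an aryl C–H and the C1 carbonyl to an aryl C–B bond, leaving two identical 4-methoxyphenol rings on a (CH2)13 tether.
- Each benzene ring is then cut at three bonds, C(OMe)–C(Me), C(B)–C(OH) and C(OH)–C(chain), into an alkenyl(methoxy)carbene chromium unit, one CO ligand and 1-propynyl-Bpin. The alkenylcarbene is cut at its C=C bond into methoxy(methyl)carbene chromium and a C15 dialdehyde.
- Enabling feature: in each quinone ring the O-methylated carbon C5 and the hydroxylated carbon C2 are para. This is the carbene-carbon/CO-carbon relationship of a Dötz benzannulation, so OMe and OH are differentiated by origin. The C-methyl carbon C6 and the carbonyl carbon C1 are the two alkyne carbons.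
- Forward: pentadecanolide gives the C15 dialdehyde; a twofold aldol condensation with the carbene complex joins the chain; one twofold benzannulation closes both rings; MOM protection, C–B oxidation, aerobic para-oxidation and MOM removal finish.
- Stereochemistry: the target has no stereocentre. The only stereo-element on the way, the E geometry of the two alkenylcarbene double bonds, comes from E1cB elimination and is consumed in the annulation.

Key step: step 5

Remark: the target is drawn as the 2-hydroxy-1,4-benzoquinone tautomer; chromium left on the new rings after the annulation is taken to leave in air as carbon monoxide and chromium sesquioxide.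

**Step 1**
Reactants: 1 chromium hexacarbonyl Cr(CO)6; 2 methyllithium
Product: 4 pentacarbonyl(1-methoxyethylidene)chromium, via lithium acetylpentacarbonylchromate 3 (not isolated)
Conditions: MeLi, Et2O, 0 °C to rt; then Me3OBF4, CH2Cl2/H2O, 0 °C
Reagents that add atoms: trimethyloxonium tetrafluoroborate, C[O+](C)C.F[B-](F)(F)F
Why: Fischer carbene synthesis, in which MeLi adds to a CO ligand and the resulting acyl chromate is O-methylated by the hard oxonium salt, so that the former CO carbon and the methyl carbon later become two adjacent ring atoms.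

**Step 2**
Reactants: 5 pentadecan-15-olide (oxacyclohexadecan-2-one)
Product: 6 pentadecane-1,15-diol
Conditions: LiAlH4, THF, 0 °C to reflux; aqueous NaOH work-up
Reagents that add atoms: none
Why: Hydride reduction of a lactone to the diol is a standard ester reduction and creates no stereocentre.

**Step 3**
Reactants: 6 pentadecane-1,15-diol
Product: 7 pentadecanedial
Conditions: TEMPO (cat.), PhI(OAc)2, CH2Cl2, rt
Reagents that add atoms: none
Why: The oxoammonium-mediated TEMPO/PhI(OAc)2 oxidation of unhindered primary alcohols should stop at the aldehyde without over-oxidation to the acid.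

**Step 4**
Reactants: 4 pentacarbonyl(1-methoxyethylidene)chromium (2.3 equiv); 7 pentadecanedial
Product: 11 [(2E,17E)-1,19-dimethoxynonadeca-2,17-diene-1,19-diylidene]bis(pentacarbonylchromium), via lithiated carbene complex 8 (not isolated), via dilithium bis-aldolate 9 (not isolated), via bis-mesylate 10 (not isolated)
Conditions: n-BuLi, THF, −78 °C; 7, −78 to −30 °C; then MsCl, Et3N, −30 °C to rt
Reagents that add atoms: none
Why: Aldol condensation of a Fischer carbene complex, in which the α-CH of 4 (as acidic as a 1,3-dicarbonyl) is deprotonated, the anion adds to both formyl groups, and mesylation followed by E1cB elimination should give the conjugated E-alkenylcarbene at each chain end, destroying the two carbinol stereocentres of 9 and 10.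

**Step 5**
Reactants: 11 [(2E,17E)-1,19-dimethoxynonadeca-2,17-diene-1,19-diylidene]bis(pentacarbonylchromium); 12 4,4,5,5-tetramethyl-2-(prop-1-yn-1-yl)-1,3,2-dioxaborolane (3 equiv)
Product: 14 6,6′-(tridecane-1,13-diyl)bis[4-methoxy-3-methyl-2-(4,4,5,5-tetramethyl-1,3,2-dioxaborolan-2-yl)phenol], via bis(tricarbonylchromium) arene complex 13 (not isolated)
Conditions: THF (0.05 M), 50 °C, argon, 16 h; then air, rt
Reagents that add atoms: none
Why: Each pentacarbonyl carbene loses CO, the alkyne inserts into Cr=C so that its methyl-bearing carbon bonds to the methoxycarbene carbon, a CO ligand inserts to give a chromium-bound dienylketene, and this closes and enolises to the phenol (Dötz benzannulation, a formal [3+2+1] assembly of alkenylcarbene, alkyne and CO). The closest known reaction type is the benzannulation of alkenyl(alkoxy)carbene chromium complexes with 1-alkynylboronic esters and other internal alkynes, which is also known to run twice on bis-carbene complexes. Each benzene ring is closed by a thermal 6π-electrocyclisation of the dienylketene (ketene carbon onto the alkene terminus that carries the chain), after which the hydrogen on that terminus moves to oxygen to aromatise. No stereocentre is formed. The selectivity needed is the orientation of alkyne insertion, and it should be secured by the size difference between Bpin and methyl: the bulky boryl carbon stays next to chromium and hence next to the CO-derived carbon, the normal large-group-ortho-to-hydroxyl rule. The alkenyl (not aryl) carbene, THF as solvent and the hydrogen on the alkene terminus favour the phenol over cyclobutenone, furan or non-aromatisable cyclohexadienone products, and the thirteen-carbon tether keeps the two carbene ends independent.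

**Step 6**
Reactants: 14 6,6′-(tridecane-1,13-diyl)bis[4-methoxy-3-methyl-2-(4,4,5,5-tetramethyl-1,3,2-dioxaborolan-2-yl)phenol]
Product: 15 1,13-bis[5-methoxy-2-(methoxymethoxy)-4-methyl-3-(4,4,5,5-tetramethyl-1,3,2-dioxaborolan-2-yl)phenyl]tridecane
Conditions: NaH, MOMCl, DMF, 0 °C to rt
Reagents that add atoms: chloromethyl methyl ether (MOMCl), COCCl
Why: Williamson-type O-alkylation of the phenoxide masks the CO-derived hydroxyl with an acetal that cannot migrate to the neighbouring oxygen, so the hydroxyl made in step 7 will be the only free phenol.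

**Step 7**
Reactants: 15 1,13-bis[5-methoxy-2-(methoxymethoxy)-4-methyl-3-(4,4,5,5-tetramethyl-1,3,2-dioxaborolan-2-yl)phenyl]tridecane
Product: 16 3,3′-(tridecane-1,13-diyl)bis[5-methoxy-2-(methoxymethoxy)-6-methylphenol]
Conditions: H2O2 (30% aq), NaOH, THF, 0 °C
Reagents that add atoms: hydrogen peroxide, OO
Why: Oxidation of an arylboronic ester by basic hydroperoxide proceeds through a 1,2-aryl shift from boron to oxygen, placing the phenol exactly where the alkyne delivered boron.

**Step 8**
Reactants: 16 3,3′-(tridecane-1,13-diyl)bis[5-methoxy-2-(methoxymethoxy)-6-methylphenol]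
Product: 17 3,3′-(tridecane-1,13-diyl)bis[5-methoxy-2-(methoxymethoxy)-6-methylcyclohexa-2,5-diene-1,4-dione]
Conditions: O2 (1 atm), Co(salen) (C16H14CoN2O2, divalent cobalt, 10 mol %), DMF, rt
Reagents that add atoms: dioxygen, O=O
Why: Cobalt–salen/O2 oxidation of a phenol with a free para position (the aerobic counterpart of the Teuber reaction) should give the p-benzoquinone, and in each ring the only unsubstituted carbon is para to the free hydroxyl, so the new carbonyl oxygen has one possible site.

**Step 9**
Reactants: 17 3,3′-(tridecane-1,13-diyl)bis[5-methoxy-2-(methoxymethoxy)-6-methylcyclohexa-2,5-diene-1,4-dione]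
Product: 18 3,3′-(tridecane-1,13-diyl)bis(2-hydroxy-5-methoxy-6-methylcyclohexa-2,5-diene-1,4-dione) (target)
Conditions: 2 M aq HCl, THF, rt
Reagents that add atoms: none
Why: Acid hydrolysis of the MOM acetal, here the acetal of a vinylogous acid and therefore especially labile, should release the 2-hydroxyquinone under conditions too mild to cleave the vinylogous methyl ester.

**Compound list**

1 | chromium hexacarbonyl Cr(CO)6 | O=C=[Cr](=C=O)(=C=O)(=C=O)(=C=O)=C=O | starting material
2 | methyllithium | [Li]C | starting material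
3 | lithium acetylpentacarbonylchromate | [Li+].CC([O-])=[Cr](=C=O)(=C=O)(=C=O)(=C=O)=C=O | intermediate (not isolated)
4 | pentacarbonyl(1-methoxyethylidene)chromium | COC(C)=[Cr](=C=O)(=C=O)(=C=O)(=C=O)=C=O | intermediate
5 | pentadecan-15-olide (oxacyclohexadecan-2-one) | O=C1CCCCCCCCCCCCCCO1 | starting material
6 | pentadecane-1,15-diol | OCCCCCCCCCCCCCCCO | intermediate
7 | pentadecanedial | O=CCCCCCCCCCCCCCC=O | intermediate
8 | lithium salt of the α-carbanion of 4 | [Li+].[CH2-]C(OC)=[Cr](=C=O)(=C=O)(=C=O)(=C=O)=C=O | intermediate (not isolated)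
9 | dilithium 1,19-dimethoxy-1,19-bis(pentacarbonylchromio)nonadecane-1,19-diylidene-3,17-diolate (mixture of diastereomers, stereocentres removed in the same step) | [Li+].[Li+].COC(CC([O-])CCCCCCCCCCCCCC([O-])CC(OC)=[Cr](=C=O)(=C=O)(=C=O)(=C=O)=C=O)=[Cr](=C=O)(=C=O)(=C=O)(=C=O)=C=O | intermediate (not isolated)
10 | 3,17-bis(methanesulfonyloxy) analogue of 9 (mixture of diastereomers) | COC(CC(OS(C)(=O)=O)CCCCCCCCCCCCCC(OS(C)(=O)=O)CC(OC)=[Cr](=C=O)(=C=O)(=C=O)(=C=O)=C=O)=[Cr](=C=O)(=C=O)(=C=O)(=C=O)=C=O | intermediate (not isolated)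
11 | [(2E,17E)-1,19-dimethoxynonadeca-2,17-diene-1,19-diylidene]bis(pentacarbonylchromium) | COC(=[Cr](=C=O)(=C=O)(=C=O)(=C=O)=C=O)/C=C/CCCCCCCCCCCCC/C=C/C(OC)=[Cr](=C=O)(=C=O)(=C=O)(=C=O)=C=O | intermediate
12 | 4,4,5,5-tetramethyl-2-(prop-1-yn-1-yl)-1,3,2-dioxaborolane | CC#CB1OC(C)(C)C(C)(C)O1 | starting material
13 | bis(tricarbonylchromium) complex of 14 (each new benzene ring η6-bound to one Cr(CO)3; the two metal fragments are drawn apart from the arene) | COc1cc(CCCCCCCCCCCCCc2cc(OC)c(C)c(B3OC(C)(C)C(C)(C)O3)c2O)c(O)c(B2OC(C)(C)C(C)(C)O2)c1C.O=C=[Cr](=C=O)=C=O.O=C=[Cr](=C=O)=C=O | intermediate (not isolated)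
14 | 6,6′-(tridecane-1,13-diyl)bis[4-methoxy-3-methyl-2-(4,4,5,5-tetramethyl-1,3,2-dioxaborolan-2-yl)phenol] | COc1cc(CCCCCCCCCCCCCc2cc(OC)c(C)c(B3OC(C)(C)C(C)(C)O3)c2O)c(O)c(B2OC(C)(C)C(C)(C)O2)c1C | intermediate
15 | 1,13-bis[5-methoxy-2-(methoxymethoxy)-4-methyl-3-(4,4,5,5-tetramethyl-1,3,2-dioxaborolan-2-yl)phenyl]tridecane | COc1cc(CCCCCCCCCCCCCc2cc(OC)c(C)c(B3OC(C)(C)C(C)(C)O3)c2OCOC)c(OCOC)c(B2OC(C)(C)C(C)(C)O2)c1C | intermediate
16 | 3,3′-(tridecane-1,13-diyl)bis[5-methoxy-2-(methoxymethoxy)-6-methylphenol] | COc1cc(CCCCCCCCCCCCCc2cc(OC)c(C)c(O)c2OCOC)c(OCOC)c(O)c1C | intermediate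
17 | 3,3′-(tridecane-1,13-diyl)bis[5-methoxy-2-(methoxymethoxy)-6-methylcyclohexa-2,5-diene-1,4-dione] | COC1=C(C)C(=O)C(OCOC)=C(CCCCCCCCCCCCCC2=C(OCOC)C(=O)C(C)=C(OC)C2=O)C1=O | intermediate
18 | 3,3′-(tridecane-1,13-diyl)bis(2-hydroxy-5-methoxy-6-methylcyclohexa-2,5-diene-1,4-dione) | COC1=C(C)C(=O)C(O)=C(CCCCCCCCCCCCCC2=C(O)C(=O)C(C)=C(OC)C2=O)C1=O | target

**Count**

Total steps: 9. Longest linear sequence: 8 (steps 2 to 9; step 1 is a one-step branch that joins at step 4).

**Steps most likely to fail**

Step 5. What may go wrong is leakage of regiocontrol in the alkyne insertion, protodeboronation of the ortho-hydroxyaryl boronate during annulation or air work-up, and incomplete reaction at the second carbene end. The fallback sets out from 11 and comes back at 14, moving C–B bond formation out of the annulation. 11 is annulated under the same thermal conditions with commercial 1-(trimethylsilyl)propyne, whose silyl group takes the large-substituent position next to the new hydroxyl, to give 6,6′-(tridecane-1,13-diyl)bis[4-methoxy-3-methyl-2-(trimethylsilyl)phenol] F1. Ipso-borodesilylation (BCl3, CH2Cl2, 0 °C; then pinacol, Et3N) then replaces silicon by boron at the same carbon and gives 14.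

Step 4. What may go wrong is self-aldol reaction of the enolisable dialdehyde, reversal of the aldol addition before the alkoxide is trapped, and conjugate addition of remaining carbene anion to the alkenylcarbene already formed. The fallback sets out from 7 and comes back at 11, building the carbene carbon–alkene bond instead of the C=C bond. Takai olefination of 7 (CrCl2, CHI3, THF/dioxane) gives (1E,16E)-1,17-diiodoheptadeca-1,16-diene F2. Iodine–lithium exchange (t-BuLi, Et2O, −78 °C) gives (1E,16E)-1,17-dilithioheptadeca-1,16-diene F3, which adds to two molecules of 1 to give the dilithium bis(acylchromate) F4. O-methylation with Me3OBF4 gives 11 (twofold Fischer carbene synthesis).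

Step 8. What may go wrong is C–C coupling of the phenoxyl radicals at the free para position, giving dimers or oligomers, and attack at the ortho carbon with loss of the MOM group. The fallback sets out from 14 and comes back at 18, using the electrophilicity of an ortho-quinone instead of a radical para-oxygenation and needing no protecting group. Oxidation of 14 (H2O2, NaOH, THF) gives 3,3′-(tridecane-1,13-diyl)bis(5-methoxy-6-methylbenzene-1,2-diol) F5. Ag2O in Et2O gives 3,3′-(tridecane-1,13-diyl)bis(5-methoxy-6-methylcyclohexa-3,5-diene-1,2-dione) F6. Thiele–Winter acetoxylation (Ac2O, cat. H2SO4) adds acetate at the only hydrogen-bearing ring carbon and gives 3,3′-(tridecane-1,13-diyl)bis(5-methoxy-6-methylbenzene-1,2,4-triyl) hexaacetate F7. Methanolysis in air (K2CO3, MeOH) frees the 1,2,4-triol, which should autoxidise to 18.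

**Further compounds**

F1 | step 5 | 6,6′-(tridecane-1,13-diyl)bis[4-methoxy-3-methyl-2-(trimethylsilyl)phenol] | COc1cc(CCCCCCCCCCCCCc2cc(OC)c(C)c([Si](C)(C)C)c2O)c(O)c([Si](C)(C)C)c1C
F2 | step 4 | (1E,16E)-1,17-diiodoheptadeca-1,16-diene | I/C=C/CCCCCCCCCCCCC/C=C/I
F3 | step 4 | (1E,16E)-1,17-dilithioheptadeca-1,16-diene | [Li]/C=C/CCCCCCCCCCCCC/C=C/[Li]
F4 | step 4 | dilithium (2E,17E)-1,19-bis(pentacarbonylchromio)nonadeca-2,17-diene-1,19-diylidene-1,19-diolate | [Li+].[Li+].[O-]C(=[Cr](=C=O)(=C=O)(=C=O)(=C=O)=C=O)/C=C/CCCCCCCCCCCCC/C=C/C([O-])=[Cr](=C=O)(=C=O)(=C=O)(=C=O)=C=O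
F5 | step 8 | 3,3′-(tridecane-1,13-diyl)bis(5-methoxy-6-methylbenzene-1,2-diol) | COc1cc(CCCCCCCCCCCCCc2cc(OC)c(C)c(O)c2O)c(O)c(O)c1C
F6 | step 8 | 3,3′-(tridecane-1,13-diyl)bis(5-methoxy-6-methylcyclohexa-3,5-diene-1,2-dione) | COC1=C(C)C(=O)C(=O)C(CCCCCCCCCCCCCC2=CC(OC)=C(C)C(=O)C2=O)=C1
F7 | step 8 | 3,3′-(tridecane-1,13-diyl)bis(5-methoxy-6-methylbenzene-1,2,4-triyl) hexaacetate | COc1c(C)c(OC(C)=O)c(OC(C)=O)c(CCCCCCCCCCCCCc2c(OC(C)=O)c(OC)c(C)c(OC(C)=O)c2OC(C)=O)c1OC(C)=O
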